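In a one-step world the target, once made, stays, and you would charge partner freely; here partner also attacks the target, so your next run must choose between 1.20 equiv and 1.80 equiv.

| setting | Monday's | Friday's |
|---|---|---|
| starting material | 0.50 M | 0.50 M |
| partner | 1.20 equiv | 1.80 equiv |
| time | 40 min | 40 min |

    open intermediate + second intermediate → target (k1 = 0.209 M⁻¹ s⁻¹)
    partner → second intermediate (k2 = 0.00151 s⁻¹)
    2 open intermediate → homo product (k3 = 0.386 M⁻¹ s⁻¹)
    partner + target → over-reaction product (k4 = 0.00635 M⁻¹ s⁻¹)
    starting material → open intermediate (k5 = 0.00164 s⁻¹)

1. which of these there is most of at the end, counted by the starting material in it, Monday's (over-reaction product / target / homo product / starting material)
2. which of these there is most of at the end, counted by the starting material in it, Friday's (over-reaction product / target / homo product / starting material)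
3. how much there is at the end of the one of these that leads, in percent of the starting material charged: Monday's
4. how much there is at the end of the one of these that leads, in percent of the starting material charged: Friday's

Ask first at what level the attack on target matches its supply. Target is supplied by the opening of starting material, less what goes to homo product, and partner attacks it at a rate proportional to both their concentrations. Starting material has a half-life of 7.0 min by step 5 alone and partner one of 7.7 min by step 2 alone, both shorter than the run, so neither supply nor attack holds still and I expect no true steady state. As a yardstick I therefore take the target concentration at which attack equals opening with starting material and partner at their charged ratio, the opening constant over the attack constant times the equivalents of partner: the balance level 0.215 M on Monday's and 0.143 M on Friday's. It does not contain the concentration of starting material.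

Early on, open intermediate has dimerisation to itself. Coupling catches up near 0.120 M of second intermediate, and the share of the charge opened until partner has fed that much is 21.8% on Monday's and 14.5% on Friday's; I count it as homo product.

My reckoning for Monday's gives target at 43.0%. For Friday's it gives over-reaction product, with the remainder as my upper estimate of 56.8%. On these estimates the extra partner takes 7.3 percentage points off homo product and 14 points off target, and since target is the product wanted, I would keep Monday's charge.

The forecast gave over-reaction product at 40% on Monday's and over-reaction product at 58% on Friday's, holding that “over-reaction product leads both runs”.

The simulation gives target at 41.6% on Monday's and over-reaction product at 43.7% on Friday's. The attack of partner on target is the main reason Friday's target stands at 37.4%: the run without that step holds 81.9%. Friday's flask holds 4.2 points less target and 11 points less homo product than Monday's, so target falls by less than my estimate. Friday's target still ended 8.7 points above its balance level. Friday's recipe at 0.30 M keeps the same molar level, which is now 47.7% of that smaller charge, and that flask ended with target leading at 44.5%.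

All constants stand for no real mixture; the flask was simulated.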